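## Structural features

The target is a flavonol: a 4H-chromen-4-one (benzo ring A fused to pyranone ring C) carrying a 3,4,5-trimethoxyphenyl ring B on C2 through the single C2–C1' bond. It has no stereocentre and no further ring. Ring A is fully substituted except for C6–H (5-OH, 7-OMe, 8-OMe, O1 on C8a), ring C carries the enolic 3-OH, and ring B has three contiguous methoxy groups at C3', C4' and C5' between C2'–H and C6'–H. Of the seven peripheral oxygens, five are methyl ethers and two are free hydroxyls, and the free ones are exactly the two that flank the C4 carbonyl and are hydrogen-bonded to it. The real difficulty is therefore the differentiation of these oxygens rather than the skeleton, together with keeping the 5,7,8-pattern of ring A, which in 5-hydroxyflavones can isomerise to the 5,6,7-pattern by opening and reclosure of ring C in hot acid. Fragile points are the flavonol enol (easily oxidised as its anion), the electron-rich C6 of ring A, the two methoxy groups crowded between two oxygens (8-OMe and 4'-OMe) and, on the route, the electrophilic 2-ethynylchromone. The key step exploits ring B: the unit C3'(O)–C4'(O)–C5'(O) flanked by two CH groups maps onto 3,4-dimethoxyfuran, whose two methoxy groups become the 4'- and 5'-methoxy groups and whose ring oxygen becomes the 3'-oxygen, while C1' and C2' are the two carbons of an alkyne on C2 of ring C.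

## Logic of the disconnections

16 ⇒ 15. The 3-O–H and 5-O–H bonds are traced back to a benzyl ether at O3 and a methyl ether at O5. These are the only two ethers that chelate a Lewis acid together with the C4 carbonyl, so one reagent can address both. The gain is that every oxygen is capped in all earlier intermediates and the 5-oxygen needs no separate protecting group, since it comes as its methyl ether from 1. The demand on the forward step is to cleave exactly two of seven ethers without transferring the benzyl cation to C6.

15 ⇒ 14. The 3'-O–CH3 bond is cut. The reason is that the ring-forming step delivers this oxygen as a hydroxyl. The forward step is trivial because 14 has only one free hydroxyl.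

14 ⇒ 11 + 12 (through 13). The bonds C1'–C6' and C2'–C3' are cut and the 3'-oxygen is returned to a bridge between C3' and C6'. Ring B disappears completely: four of its carbons and all three of its oxygens come from 12, and C1' and C2' are the alkyne carbons of 11. Because 12 is symmetric, bond formation has no regiochemical question, and the step is convergent. The demands are three:
- the alkyne must be dienophilic enough;
- the bridge must ionise at the bridgehead next to C1';
- the alkyne terminus must be C–H, since a silyl group there would slow the cycloaddition and stabilise the wrong bridgehead cation through the β-silicon effect.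

11 ⇒ 10 ⇒ 8 + 9. First the terminal C–H is traced to C–Si, then the C2–C(sp) bond is cut. The reactive enynone 11 is stored as its silyl derivative 10 and released cold just before use. The two alkyne carbons come from 9, and 8 is a vinylogous acyl iodide that should couple at room temperature. The demands are a non-nucleophilic amine in the coupling and a buffered, non-basic desilylation.

8 ⇒ 6. The C2–I bond is cut. C2–H is the only C–H of ring C, lies next to O1 and is flanked by the coordinating 3-benzyloxy group, so it can be replaced by directed metalation. The demand is a base that leaves the carbonyl, the benzylic CH2 and C6–H alone.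

6 ⇒ 5 ⇒ 3. The O–benzyl bond and then the C3–O bond are cut. The 3-oxygen is introduced by oxidising the C2=C3 enol-ether bond of a plain chromone. The demand is an oxidant that spares ring A.

3 ⇒ 1 (through 2). O1–C2 and C2–C3 are cut, and C2 is supplied as a formyl equivalent. This reaches 1, in which the complete oxygen pattern of ring A is already fixed. Since 1 has only one free phenol, only the 5,7,8-chromone can form. Compounds 9 and 12 are bought.

## Other disconnections considered

Alternative 1: The cut removes C2 as a one-carbon unit: C2–C3 and C2–C1' are broken and ring C is opened at O1–C2. This leaves the ring A ketone 2-(benzyloxy)-1-[2-(benzyloxy)-3,4,6-trimethoxyphenyl]ethan-1-one A1, the aryl iodide 5-iodo-1,2,3-trimethoxybenzene A2 and carbon monoxide A3.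
- Forward key step: a zerovalent palladium catalyst with a wide-bite-angle diphosphine would insert into the C–I bond of A2, take up A3 to give an aroylpalladium species and acylate the enolate of A1 at carbon. The product would be the open-chain 2-benzyloxy-1,3-diketone A4 (racemic and enolisable, so its stereocentre is of no consequence). Hydrogenolysis of both benzyl ethers and acid cyclodehydration would close ring C to the flavonol A5, and peri-demethylation would give 16.
- In its favour: three components are joined in one step; ring B is bought with its three methoxy groups in place, so no question arises about where an oxygen ends up; carbonylative α-arylation of aryl ketones to 1,3-diketones is an established reaction type.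
- Against it here: the enolate of an α-alkoxy ketone next to a di-ortho-substituted aryl group is an untried partner. A4 is more acidic than A1, would consume base and would invite O-acylation or retro-Claisen cleavage. A2 is electron-rich and therefore a slow electrophile. A1 itself needs about three steps from 1 (O-benzylation, α-oxygenation, benzylation of a base-sensitive α-hydroxy ketone).
- Comparison, structure: the alternative is the better of the two for ring B, which it does not have to build, whereas the chosen plan must steer the bridge opening.
- Comparison, mechanism: both key steps are unproven on their exact substrates. The alternative forms only the chain and needs a separate ring closure; the chosen plan forms and aromatises a ring in one pot.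
- Comparison, step economy: the alternative is better (about seven steps against nine). Its endgame needs the same peri-demethylation and is the equal of the chosen plan there.

Alternative 2: The cut runs across ring C at C3–C4 and O1–C2. It separates a ring A quinoketene, 2,3,5-trimethoxy-6-(oxomethylidene)cyclohexa-2,4-dien-1-one A7, stored as the benzodioxinone 5,7,8-trimethoxy-2,2-dimethyl-4H-1,3-benzodioxin-4-one A6, from the enamine 4-[2-(benzyloxy)-1-(3,4,5-trimethoxyphenyl)ethenyl]morpholine A8, which carries ring B and the 3-oxygen.
- Forward key step: thermolysis of A6 would release A7 by retro-[4+2] loss of its ketone fragment. The nucleophilic β-carbon of A8 would add to the ketene carbon (C3–C4), the phenoxide would close onto the iminium carbon (O1–C2, six-membered and polarity-matched), and loss of the secondary amine would aromatise ring C to A9, which has the same structure as 15.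
- In its favour: two fragments of similar size meet in the ring-forming step; the orientation is dictated by the polarity of ketene and enamine; no metal is needed; the product enters the chosen route at 15, so neither the O-methylation nor any ring B chemistry is required.
- Against it here: a benzo-fused dioxinone gives up the aromaticity of ring A on opening and would need forcing heat or light. The amine set free can capture A7 as a salicylamide. A8 is a hindered, hydrolytically labile enamine of an α-alkoxy ketone and would form as a mixture of geometric isomers. The salicylic acid behind A6 is not a catalogue compound and would cost about three steps from 1.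
- Comparison, structure: it builds ring C and buys ring B, which is the equal of the chosen plan in convergence and better in that the 3'-oxygen needs no regiocontrol.
- Comparison, mechanism: both are pericyclic cascades ending in aromatisation. The alternative has an unambiguous orientation (better) but a less accessible reactive intermediate (worse).
- Comparison, step economy: about equal in total (roughly eight steps), with a shorter longest linear sequence, which counts for the alternative.

Alternative 3: The cut is made in ring A at C4a–C5, with C8–C8a traced to an earlier carbonyl addition. Ring A is then assembled on a preformed pyranone, 3-(benzyloxy)-2-(3,4,5-trimethoxyphenyl)-4H-pyran-4-one A10, from 3-methoxycyclobut-3-ene-1,2-dione A11.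
- Forward key step: metalation of A10 at C6 and addition to the ketone-like carbonyl of A11 would give the racemic cyclobutenone 4-[5-(benzyloxy)-4-oxo-6-(3,4,5-trimethoxyphenyl)-4H-pyran-2-yl]-4-hydroxy-3-methoxycyclobut-2-en-1-one A12. Heating would open A12 (4π electrocyclic) to a dienylketene, whose 6π closure onto pyranone C5 and tautomerisation would give the 5,8-hydroquinone A13. O-Methylation of the unchelated 8-hydroxyl to A14 and hydrogenolysis would give 16.
- In its favour: the 5-hydroxyl is born free and chelated, so no peri-demethylation is needed and the last step is a neutral hydrogenolysis. The orientation of the annulation follows from the site of the carbonyl addition. Moore cyclisations onto alkenyl and heteroaryl π-bonds are thermally reliable.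
- Against it here: ring A, the one ring that can be bought complete in 1, is the ring that is built. A10 needs its own multistep synthesis carrying ring B. The stability of the metalated pyranone and the regiochemistry of its addition to unsymmetrical A11 are uncertain. A13 is an air-sensitive hydroquinone, and its 8-hydroxyl must be methylated without touching the 5-hydroxyl.
- Comparison, structure: the chosen plan builds ring B, for which the furan supplies the full oxygen pattern. The alternative builds ring A, which can be bought, so it puts its effort in the less useful place.
- Comparison, mechanism: both are thermal pericyclic sequences ending in aromatisation. The alternative is the equal of the chosen plan in predictability of the ring closure and better in the chemoselectivity of its endgame.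
- Comparison, step economy: worse, at an estimated eleven to twelve steps.

Key step: step 7

Remark on the chemistry: 1, 9 and 12 are treated as purchasable catalogue compounds; the target has no stereocentre, and the stereocentres of 4 and 13 are transient and racemic.

## Route

Step 1
Reactants: 1 2'-hydroxy-3',4',6'-trimethoxyacetophenone
Product: 3 5,7,8-trimethoxy-4H-chromen-4-one, via enaminone 2 (not isolated)
Conditions: Me2NCH(OMe)2, toluene, 100 °C; then conc. HCl, CH2Cl2, 40 °C
Reagents that add atoms: N,N-dimethylformamide dimethyl acetal, COC(OC)N(C)C
Why: Condensation of the methyl ketone with the amide acetal gives the (E)-enaminone; acid then lets the single phenol oxygen add to the β-carbon and expel dimethylamine, the standard enaminone synthesis of 2,3-unsubstituted chromones, and the methyl ethers are inert.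

Step 2
Reactants: 3 5,7,8-trimethoxy-4H-chromen-4-one
Product: 5 3-hydroxy-5,7,8-trimethoxy-4H-chromen-4-one, via epoxide 4 (not isolated)
Conditions: dimethyldioxirane (acetone), CH2Cl2, 0 °C → rt; evaporate; then p-TsOH·H2O (cat.), CH2Cl2, rt
Reagents that add atoms: dimethyldioxirane, CC1(C)OO1
Why: Neutral epoxidation of the C2=C3 enol-ether bond followed by acid opening at C2 (oxocarbenium ion stabilised by O1) and loss of H3 gives the enol, the known epoxidation–isomerisation route from chromones to 3-hydroxychromones; the oxidant is removed before the oxidisable enol is formed.

Step 3
Reactants: 5 3-hydroxy-5,7,8-trimethoxy-4H-chromen-4-one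
Product: 6 3-(benzyloxy)-5,7,8-trimethoxy-4H-chromen-4-one
Conditions: BnBr, K2CO3, DMF, rt
Reagents that add atoms: benzyl bromide, BrCc1ccccc1
Why: Williamson etherification of the acidic enolic 3-OH, the only acidic site; O-alkylation of 3-hydroxychromones with K2CO3 in DMF is routine.

Step 4
Reactants: 6 3-(benzyloxy)-5,7,8-trimethoxy-4H-chromen-4-one
Product: 8 3-(benzyloxy)-2-iodo-5,7,8-trimethoxy-4H-chromen-4-one, via 2-lithiochromone 7 (not isolated)
Conditions: LiN(iPr)2, THF, −78 °C; then I2, THF, −78 → −20 °C
Reagents that add atoms: iodine, II
Why: Directed metalation: C2–H is the only C–H of ring C, is acidified by O1 and flanked by the coordinating 3-benzyloxy group, so the hindered amide base removes it at −78 °C without adding to the carbonyl or touching the benzylic CH2 or C6–H; the vinyl-lithium cannot eliminate and is trapped by iodine.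

Step 5
Reactants: 8 3-(benzyloxy)-2-iodo-5,7,8-trimethoxy-4H-chromen-4-one; 9 ethynyltrimethylsilane
Product: 10 3-(benzyloxy)-5,7,8-trimethoxy-2-[(trimethylsilyl)ethynyl]-4H-chromen-4-one
Conditions: PdCl2(PPh3)2 (cat.), CuI (cat.), i-Pr2NEt, THF, rt
Reagents that add atoms: none
Why: Sonogashira coupling; the β-iodo enone (a vinylogous acyl iodide) should add oxidatively to zerovalent palladium at room temperature, the hindered tertiary amine cannot displace iodide at C2, and the silyl group blocks a second coupling and masks the alkyne.

Step 6
Reactants: 10 3-(benzyloxy)-5,7,8-trimethoxy-2-[(trimethylsilyl)ethynyl]-4H-chromen-4-one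
Product: 11 3-(benzyloxy)-2-ethynyl-5,7,8-trimethoxy-4H-chromen-4-one
Conditions: Bu4NF, AcOH, THF, −20 → 0 °C
Reagents that add atoms: none
Why: Fluoride-induced protodesilylation of the C(sp)–Si bond; acetic acid buffers the medium so that the acetylide is protonated at once and no basic or nucleophilic species is left to add to the electrophilic enynone, which is used directly in step 7.

Step 7
Reactants: 11 3-(benzyloxy)-2-ethynyl-5,7,8-trimethoxy-4H-chromen-4-one; 12 3,4-dimethoxyfuran
Product: 14 3-(benzyloxy)-2-(3-hydroxy-4,5-dimethoxyphenyl)-5,7,8-trimethoxy-4H-chromen-4-one, via oxanorbornadiene adduct 13 (not isolated)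
Conditions: 12 (3 equiv), toluene, 90 °C, sealed tube; evaporate; then CF3CO2H (excess), CH2Cl2, 0 °C → rt
Reagents that add atoms: none
Why: Proposed new method: the closest known reaction type is the Diels–Alder addition of 3,4-dialkoxyfurans to ynones and ynoates followed by acid isomerisation of the 7-oxanorbornadiene to a phenol, whereas an alkyne activated only vinylogously through the C2=C3–C4=O unit of a chromone has not served as the dienophile. The HOMO of electron-rich 12 and the LUMO of enynone 11 should combine in a concerted, suprafacial intermolecular [4+2] cycloaddition that forms C1'–C6' and C2'–C3' at once and closes the six-membered carbocycle as the oxa-bridged diene 13; since 12 is C2v-symmetric this event has no regiochemical question, and running it without acid avoids Friedel–Crafts-type conjugate addition of a furan α-carbon to the alkyne. The two bridgehead stereocentres of 13 are tied to each other by the bicycle, arise as a racemate and vanish on aromatisation, so no stereocontrol is needed. With excess acid the chromone carbonyl, the most basic site, is protonated first and ring C becomes a 4-hydroxybenzopyrylium ion. The bridge should therefore ionise at the bridgehead next to C1' (future C6'), because that cyclohexadienyl cation carries its charge on C2', C4' and C6', where the 4'-methoxy group stabilises it as an oxocarbenium ion and no charge lies on C1' beside the cationic heterocycle, whereas opening at the other bridgehead would put charge on C1' and lead to the 2'-hydroxy isomer. Loss of the C3' proton from this arenium ion, directly or after a 1,2-hydride shift to the dienone and enolisation, leaves the former bridge oxygen as the 3'-hydroxyl and makes ring B aromatic, which drives the sequence. The benzyl and methyl ethers and the chromone should tolerate the acid at or below room temperature, and the free alkyne terminus is essential because a silyl group there would favour the wrong bridgehead cation through the β-silicon effect.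

Step 8
Reactants: 14 3-(benzyloxy)-2-(3-hydroxy-4,5-dimethoxyphenyl)-5,7,8-trimethoxy-4H-chromen-4-one
Product: 15 3-(benzyloxy)-5,7,8-trimethoxy-2-(3,4,5-trimethoxyphenyl)-4H-chromen-4-one
Conditions: MeI, K2CO3, acetone, 50 °C
Reagents that add atoms: iodomethane, CI
Why: Williamson methylation of the only free hydroxyl (3'-OH); every other oxygen is already etherified, so no selectivity is required.

Step 9
Reactants: 15 3-(benzyloxy)-5,7,8-trimethoxy-2-(3,4,5-trimethoxyphenyl)-4H-chromen-4-one
Product: 16 3,5-dihydroxy-7,8-dimethoxy-2-(3,4,5-trimethoxyphenyl)-4H-chromen-4-one (3,5-dihydroxy-7,8,3',4',5'-pentamethoxyflavone)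
Conditions: BCl3, C6HMe5, CH2Cl2, −78 → 0 °C; then MeOH, aq. NaHCO3
Reagents that add atoms: none
Why: Chelation-controlled ether cleavage: BCl3 binds the C4 carbonyl together with each flanking ether oxygen, so chloride should cleave only the 3-O-benzyl ether (at −78 °C) and the peri 5-O-methyl ether (on warming), a standard dealkylation of flavones; pentamethylbenzene traps the benzyl cation so that C6 of ring A is not benzylated, and the five unchelated methyl ethers should remain.

## Compound list

1 | 2'-hydroxy-3',4',6'-trimethoxyacetophenone [1-(2-hydroxy-3,4,6-trimethoxyphenyl)ethan-1-one] | CC(=O)c1c(O)c(OC)c(OC)cc1OC | starting material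
2 | (E)-3-(dimethylamino)-1-(2-hydroxy-3,4,6-trimethoxyphenyl)prop-2-en-1-one | CN(C)/C=C/C(=O)c1c(O)c(OC)c(OC)cc1OC | intermediate (not isolated)
3 | 5,7,8-trimethoxy-4H-chromen-4-one | COc1cc(OC)c2c(=O)ccoc2c1OC | intermediate
4 | rac-2,3-epoxy-5,7,8-trimethoxychroman-4-one (cis-fused epoxide, one enantiomer drawn) | COc1cc(OC)c2c(c1OC)O[C@@H]1O[C@@H]1C2=O | intermediate (not isolated)
5 | 3-hydroxy-5,7,8-trimethoxy-4H-chromen-4-one | COc1cc(OC)c2c(=O)c(O)coc2c1OC | intermediate
6 | 3-(benzyloxy)-5,7,8-trimethoxy-4H-chromen-4-one | COc1cc(OC)c2c(=O)c(OCc3ccccc3)coc2c1OC | intermediate
7 | [3-(benzyloxy)-5,7,8-trimethoxy-4-oxo-4H-chromen-2-yl]lithium | COc1cc(OC)c2c(=O)c(OCc3ccccc3)c([Li])oc2c1OC | intermediate (not isolated)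
8 | 3-(benzyloxy)-2-iodo-5,7,8-trimethoxy-4H-chromen-4-one | COc1cc(OC)c2c(=O)c(OCc3ccccc3)c(I)oc2c1OC | intermediate
9 | ethynyltrimethylsilane (trimethylsilylacetylene) | C[Si](C)(C)C#C | starting material
10 | 3-(benzyloxy)-5,7,8-trimethoxy-2-[(trimethylsilyl)ethynyl]-4H-chromen-4-one | COc1cc(OC)c2c(=O)c(OCc3ccccc3)c(C#C[Si](C)(C)C)oc2c1OC | intermediate
11 | 3-(benzyloxy)-2-ethynyl-5,7,8-trimethoxy-4H-chromen-4-one | COc1cc(OC)c2c(=O)c(OCc3ccccc3)c(C#C)oc2c1OC | intermediate
12 | 3,4-dimethoxyfuran | COc1cocc1OC | starting material
13 | rac-3-(benzyloxy)-2-(5,6-dimethoxy-7-oxabicyclo[2.2.1]hepta-2,5-dien-2-yl)-5,7,8-trimethoxy-4H-chromen-4-one (one enantiomer drawn) | COc1cc(OC)c2c(=O)c(OCc3ccccc3)c(C3=C[C@H]4O[C@@H]3C(OC)=C4OC)oc2c1OC | intermediate (not isolated)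
14 | 3-(benzyloxy)-2-(3-hydroxy-4,5-dimethoxyphenyl)-5,7,8-trimethoxy-4H-chromen-4-one | COc1cc(OC)c2c(=O)c(OCc3ccccc3)c(-c3cc(O)c(OC)c(OC)c3)oc2c1OC | intermediate
15 | 3-(benzyloxy)-5,7,8-trimethoxy-2-(3,4,5-trimethoxyphenyl)-4H-chromen-4-one | COc1cc(OC)c2c(=O)c(OCc3ccccc3)c(-c3cc(OC)c(OC)c(OC)c3)oc2c1OC | intermediate
16 | 3,5-dihydroxy-7,8-dimethoxy-2-(3,4,5-trimethoxyphenyl)-4H-chromen-4-one | COc1cc(-c2oc3c(OC)c(OC)cc(O)c3c(=O)c2O)cc(OC)c1OC | target

## Step count and least certain steps

Total step count: 9. Longest linear sequence: 9 steps (1 → 16); 9 and 12 are bought and enter in steps 5 and 7.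

Step 7 (key step, proposed new method).
- What may go wrong: the cycloaddition may be too slow, because the 3-alkoxy group and the ring oxygen feed electron density into the enynone; thermal oligomerisation of the terminal alkyne and decomposition of the furan could then outrun it. The bridge may also ionise partly at the wrong bridgehead if the carbonyl is not fully protonated, since the 3-benzyloxy group can then stabilise charge on C1' through C2=C3. Traces of water would hydrolyse the bis(enol ether) of 13.
- Fallback (known chemistry): ring B is introduced complete. Starting from 8, Suzuki–Miyaura coupling with commercial (3,4,5-trimethoxyphenyl)boronic acid (Pd(PPh3)4, K3PO4, dioxane/H2O, 80 °C) should give 15 directly, by the established coupling of 2-halochromones to flavones. The route is rejoined at 15 and no compound outside the list is made (F0).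

Step 9.
- What may go wrong: further loss of methyl groups from the two methoxy groups crowded between two oxygens (8-OMe, 4'-OMe) on warming, incomplete cleavage of the 5-O-methyl ether if the reaction is kept cold, or transfer of the benzyl cation to C6 if the scavenger is outpaced.
- Fallback: the unmasking is split into two steps of different mechanism. Starting from 15, hydrogenolysis (H2, Pd/C, EtOAc/THF) should give 3-hydroxy-5,7,8-trimethoxy-2-(3,4,5-trimethoxyphenyl)-4H-chromen-4-one F1 without any carbocation. The peri methyl ether is then removed with anhydrous AlCl3 in MeCN at room temperature, the classical chelate-selective 5-O-demethylation of polymethoxyflavones, returning to the route at 16.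

Step 6.
- What may go wrong: conjugate addition of fluoride or adventitious base to the freed enynone, or base-induced oligomerisation of the terminal alkyne during desilylation and concentration.
- Fallback: the silyl alkyne is avoided altogether. Starting from 8, Stille coupling with tributyl(ethynyl)stannane (Pd(PPh3)4, toluene, 60 °C) under neutral conditions should give 11 directly. The route is rejoined at 11 and no compound outside the list is made (F0).

Step 2.
- What may go wrong: sluggish epoxidation of the carbonyl-deactivated enol ether with competing oxidation of the trioxygenated ring A, or oxidation of product 5 if the oxidant is not removed before the acid treatment.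
- Fallback: oxidation at C3 is replaced by nitrosation. Starting from 3, hydrogenation of the C2=C3 bond (H2, Pd/C, EtOAc) should give 5,7,8-trimethoxychroman-4-one F2. Treatment with isoamyl nitrite and HCl in EtOH should nitrosate C3 to 3-(hydroxyimino)-5,7,8-trimethoxychroman-4-one F3, which hydrolyses in the same acid to the 3,4-dione, the keto tautomer of 5. This is the classical chromanone route to 3-hydroxychromones, and the route is rejoined at 5.

## Further compounds

F0 | step 7 | none | none
F1 | step 9 | 3-hydroxy-5,7,8-trimethoxy-2-(3,4,5-trimethoxyphenyl)-4H-chromen-4-one | COc1cc(OC)c2c(=O)c(O)c(-c3cc(OC)c(OC)c(OC)c3)oc2c1OC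
F0 | step 6 | none | none
F2 | step 2 | 5,7,8-trimethoxychroman-4-one | COc1cc(OC)c2c(c1OC)OCCC2=O
F3 | step 2 | 3-(hydroxyimino)-5,7,8-trimethoxychroman-4-one (oxime geometry not defined) | COc1cc(OC)c2c(c1OC)OCC(=NO)C2=O
A1 | alternative 1 | 2-(benzyloxy)-1-[2-(benzyloxy)-3,4,6-trimethoxyphenyl]ethan-1-one | COc1cc(OC)c(C(=O)COCc2ccccc2)c(OCc2ccccc2)c1OC
A2 | alternative 1 | 5-iodo-1,2,3-trimethoxybenzene | COc1cc(I)cc(OC)c1OC
A3 | alternative 1 | carbon monoxide | [C-]#[O+]
A4 | alternative 1 | 2-(benzyloxy)-1-[2-(benzyloxy)-3,4,6-trimethoxyphenyl]-3-(3,4,5-trimethoxyphenyl)propane-1,3-dione (racemic, enolisable) | COc1cc(OC)c(C(=O)C(OCc2ccccc2)C(=O)c2cc(OC)c(OC)c(OC)c2)c(OCc2ccccc2)c1OC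
A5 | alternative 1 | 3-hydroxy-5,7,8-trimethoxy-2-(3,4,5-trimethoxyphenyl)-4H-chromen-4-one | COc1cc(OC)c2c(=O)c(O)c(-c3cc(OC)c(OC)c(OC)c3)oc2c1OC
A6 | alternative 2 | 5,7,8-trimethoxy-2,2-dimethyl-4H-1,3-benzodioxin-4-one | COc1cc(OC)c2c(c1OC)OC(C)(C)OC2=O
A7 | alternative 2 | 2,3,5-trimethoxy-6-(oxomethylidene)cyclohexa-2,4-dien-1-one | O=C=C1C(OC)=CC(OC)=C(OC)C1=O
A8 | alternative 2 | 4-[2-(benzyloxy)-1-(3,4,5-trimethoxyphenyl)ethenyl]morpholine (double-bond geometry not defined) | COc1cc(C(=COCc2ccccc2)N2CCOCC2)cc(OC)c1OC
A9 | alternative 2 | 3-(benzyloxy)-5,7,8-trimethoxy-2-(3,4,5-trimethoxyphenyl)-4H-chromen-4-one | COc1cc(OC)c2c(=O)c(OCc3ccccc3)c(-c3cc(OC)c(OC)c(OC)c3)oc2c1OC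
A10 | alternative 3 | 3-(benzyloxy)-2-(3,4,5-trimethoxyphenyl)-4H-pyran-4-one | COc1cc(-c2occc(=O)c2OCc2ccccc2)cc(OC)c1OC
A11 | alternative 3 | 3-methoxycyclobut-3-ene-1,2-dione | COC1=CC(=O)C1=O
A12 | alternative 3 | 4-[5-(benzyloxy)-4-oxo-6-(3,4,5-trimethoxyphenyl)-4H-pyran-2-yl]-4-hydroxy-3-methoxycyclobut-2-en-1-one (racemic) | COC1=CC(=O)C1(O)c1cc(=O)c(OCc2ccccc2)c(-c2cc(OC)c(OC)c(OC)c2)o1
A13 | alternative 3 | 3-(benzyloxy)-5,8-dihydroxy-7-methoxy-2-(3,4,5-trimethoxyphenyl)-4H-chromen-4-one | COc1cc(O)c2c(c1O)oc(-c1cc(OC)c(OC)c(OC)c1)c(OCc1ccccc1)c2=O
A14 | alternative 3 | 3-(benzyloxy)-5-hydroxy-7,8-dimethoxy-2-(3,4,5-trimethoxyphenyl)-4H-chromen-4-one | COc1cc(O)c2c(=O)c(OCc3ccccc3)c(-c3cc(OC)c(OC)c(OC)c3)oc2c1OC
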